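The route rests on disconnecting ring D, the 2,2-dimethyl-2H-pyran fused to C4'–C5' of ring B, from a finished, MOM-protected 8-prenylflavanone that carries only a 1,1-dimethylpropargyl ether on O4'. One thermal operation runs a [3,3] shift, enolisation, a [1,5]-H shift and an oxa-6π electrocyclisation. It passes through the vinyl ortho-quinone methide presumed for the biosynthetic prenylphenol cyclisation. The step exploits that, once ring C exists, C1' bears sp3 C2 instead of a chelating carbonyl, so that C5'–H (para to O2') is favoured over the flanked C3'–H. C2 is formed racemic, and the (2S) enantiomer is selected after the heating by transfer-hydrogenative kinetic resolution.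

Key step: step 7

Remark on the chemistry: flavanone numbering is used (rings A, B, C; ring D is the pyran with O1'', C2'', C3'', C4''). Compounds 10 to 14 are racemates, so their SMILES carry no label at C2.

Step 1
Reactants: 1 2',4',6'-trihydroxyacetophenone; 2 prenyl bromide (1-bromo-3-methylbut-2-ene)
Product: 3 1-[2,4,6-trihydroxy-3-(3-methylbut-2-en-1-yl)phenyl]ethan-1-one
Conditions: KOH (1 equiv), H2O, slow addition of 2 (1 equiv), 0 °C to rt
Reagents that add atoms: none
Why: Nuclear C-prenylation of a phloroglucinol, in which the hydrogen-bonded phenolate in water attacks the soft allylic bromide through ring carbon; C3 and C5 of 1 are equivalent, so only one mono-C-prenyl isomer can form, and one equivalent of 2 limits double alkylation.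

Step 2
Reactants: 3 1-[2,4,6-trihydroxy-3-(3-methylbut-2-en-1-yl)phenyl]ethan-1-one
Product: 4 1-[2-hydroxy-4,6-bis(methoxymethoxy)-3-(3-methylbut-2-en-1-yl)phenyl]ethan-1-one
Conditions: MOMCl (2.1 equiv), K2CO3, acetone, 0 °C to reflux
Reagents that add atoms: chloromethyl methyl ether (MOMCl), COCCl
Why: Williamson-type O-alkylation steered by chelation and crowding, in which the unchelated 4-OH and the less hindered chelatable 6-OH react while 2-OH, wedged between acetyl and prenyl, keeps the hydrogen bond and stays free for closure of ring C on the prenyl side.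

Step 3
Reactants: 5 2,4-dihydroxybenzaldehyde; 6 3-chloro-3-methylbut-1-yne
Product: 7 2-hydroxy-4-[(2-methylbut-3-yn-2-yl)oxy]benzaldehyde
Conditions: K2CO3, KI (cat.), CuI (cat.), acetone, reflux
Reagents that add atoms: none
Why: Copper-assisted O-propargylation of a phenol with a tertiary propargylic chloride, selective for 4-OH because 2-OH is locked in the hydrogen bond to the formyl group and is the poorer nucleophile.

Step 4
Reactants: 7 2-hydroxy-4-[(2-methylbut-3-yn-2-yl)oxy]benzaldehyde
Product: 8 2-(methoxymethoxy)-4-[(2-methylbut-3-yn-2-yl)oxy]benzaldehyde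
Conditions: MOMCl (1.5 equiv), K2CO3, acetone, reflux
Reagents that add atoms: chloromethyl methyl ether (MOMCl), COCCl
Why: Standard MOM protection of the chelated phenol, which leaves alkyne, tertiary ether and aldehyde untouched, avoids phenolate deactivation of the aldehyde in step 5 and later screens C3'.

Step 5
Reactants: 4 1-[2-hydroxy-4,6-bis(methoxymethoxy)-3-(3-methylbut-2-en-1-yl)phenyl]ethan-1-one; 8 2-(methoxymethoxy)-4-[(2-methylbut-3-yn-2-yl)oxy]benzaldehyde
Product: 9 (E)-2'-hydroxy-2,4',6'-tris(methoxymethoxy)-4-[(2-methylbut-3-yn-2-yl)oxy]-3'-prenylchalcone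
Conditions: KOH (aq., excess), EtOH, rt
Reagents that add atoms: none
Why: Claisen–Schmidt condensation of the only enolisable ketone with a non-enolisable aldehyde, whose E1cB dehydration gives the more stable (E)-enone while MOM acetals, alkyne and prenyl group are inert to hydroxide.

Step 6
Reactants: 9 (E)-2'-hydroxy-2,4',6'-tris(methoxymethoxy)-4-[(2-methylbut-3-yn-2-yl)oxy]-3'-prenylchalcone
Product: 10 rac-5,7,2'-tris(methoxymethoxy)-4'-[(2-methylbut-3-yn-2-yl)oxy]-8-prenylflavanone
Conditions: NaOAc, EtOH, reflux; recovered 9 is resubmitted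
Reagents that add atoms: none
Why: Base-mediated 6-endo-trig intramolecular oxa-Michael addition of the only free phenol closes ring C next to the prenyl group, the 6'-OMOM group twisting the chalcone out of conjugation and shifting the equilibrium to the flavanone; C2 is deliberately formed as a racemate.

Step 7
Reactants: 10 rac-5,7,2'-tris(methoxymethoxy)-4'-[(2-methylbut-3-yn-2-yl)oxy]-8-prenylflavanone
Product: 14 rac-5,7-bis(methoxymethoxy)-2-[7-(methoxymethoxy)-2,2-dimethyl-2H-chromen-6-yl]-8-prenylchroman-4-one, via allenyl cyclohexadienone 11 (not isolated), via ortho-allenylphenol 12 (not isolated), via vinyl ortho-quinone methide 13 (not isolated)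
Conditions: degassed o-xylene (dilute), 140 °C, Ar, base-washed glassware
Reagents that add atoms: none
Why: Heating triggers an aromatic propargyl Claisen rearrangement ([3,3]) that moves the alkyne terminus from O4' onto C5' to give allenyl dienone 11, which enolises to 12; a [1,5]-H shift from O4'–H to the central allene carbon then gives the (Z)-vinyl ortho-quinone methide 13. The closest known reaction type is the thermal cyclisation of aryl 1,1-dimethylpropargyl ethers to 2,2-dimethyl-2H-chromenes, in which the gem-dimethyl group lowers the barrier of the [3,3] step. Ring D is closed by a thermal disrotatory oxa-6π electrocyclisation of 13 that forms the O1''–C2'' bond and restores the aromaticity of ring B, the C5'–C4'' bond having been made in the [3,3] step; 13 is the species an oxidative prenylphenol cyclase is presumed to generate. No stereocentre is created in 14 (the sp3 C5' of 11 is erased on enolisation), and C2 is still racemic, so heat cannot erode stereochemical information. The step needs site selectivity for C5' over C3': C5' is para to the donor O2' and adjoins only C6'–H, whereas C3' lies between two oxygens and is screened by the MOM group, which the bulky C1' substituent turns toward C3', and ring B no longer carries the chelated ortho-acyl group that steers salicylaldehyde-type ethers to the carbon between the oxygens. The 8-prenyl group, the MOM acetals and the ketone have no thermal pathway at this temperature in a neutral hydrocarbon.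

Step 8
Reactants: 14 rac-5,7-bis(methoxymethoxy)-2-[7-(methoxymethoxy)-2,2-dimethyl-2H-chromen-6-yl]-8-prenylchroman-4-one
Product: 15 (2S)-5,7-bis(methoxymethoxy)-2-[7-(methoxymethoxy)-2,2-dimethyl-2H-chromen-6-yl]-8-prenylchroman-4-one
Conditions: RuCl[(R,R)-TsDPEN](p-cymene) (2 mol %), HCO2H/Et3N, EtOAc, rt, stopped slightly past half conversion; chromatography
Reagents that add atoms: none
Why: Kinetic resolution by Noyori asymmetric transfer hydrogenation, a known reaction type for racemic flavanones, in which the (R,R)-catalyst prefers to form (4R)-carbinols and is matched only with the cis-selective reduction of the (2R)-ketone to the (2R,4R)-flavan-4-ol, so the mismatched (2S)-ketone 15 remains and is separated, isolated alkenes being inert.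

Step 9
Reactants: 15 (2S)-5,7-bis(methoxymethoxy)-2-[7-(methoxymethoxy)-2,2-dimethyl-2H-chromen-6-yl]-8-prenylchroman-4-one
Product: 16 (2S)-5,7-dihydroxy-2-(7-hydroxy-2,2-dimethyl-2H-chromen-6-yl)-8-(3-methylbut-2-en-1-yl)chroman-4-one (target)
Conditions: conc. HCl (cat., about 2 % v/v), MeOH, 0 °C to 40 °C, quenched with NaHCO3 as soon as conversion is complete
Reagents that add atoms: none
Why: Acid-catalysed transacetalisation of the three aryl MOM ethers to methanol under mild conditions should spare the prenyl and chromene alkenes, and C2 should hold because flavanone racemisation runs mainly through base-induced retro-oxa-Michael opening, which is not available at low pH.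

Compound list
1 | 2',4',6'-trihydroxyacetophenone | CC(=O)c1c(O)cc(O)cc1O | starting material
2 | prenyl bromide | CC(C)=CCBr | starting material
3 | 1-[2,4,6-trihydroxy-3-(3-methylbut-2-en-1-yl)phenyl]ethan-1-one | CC(=O)c1c(O)cc(O)c(CC=C(C)C)c1O | intermediate
4 | 1-[2-hydroxy-4,6-bis(methoxymethoxy)-3-(3-methylbut-2-en-1-yl)phenyl]ethan-1-one | CC(=O)c1c(OCOC)cc(OCOC)c(CC=C(C)C)c1O | intermediate
5 | 2,4-dihydroxybenzaldehyde | O=Cc1ccc(O)cc1O | starting material
6 | 3-chloro-3-methylbut-1-yne | C#CC(C)(C)Cl | starting material
7 | 2-hydroxy-4-[(2-methylbut-3-yn-2-yl)oxy]benzaldehyde | C#CC(C)(C)Oc1ccc(C=O)c(O)c1 | intermediate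
8 | 2-(methoxymethoxy)-4-[(2-methylbut-3-yn-2-yl)oxy]benzaldehyde | C#CC(C)(C)Oc1ccc(C=O)c(OCOC)c1 | intermediate
9 | (E)-2'-hydroxy-2,4',6'-tris(methoxymethoxy)-4-[(2-methylbut-3-yn-2-yl)oxy]-3'-prenylchalcone | CC(C)=CCc1c(O)c(C(=O)/C=C/c2ccc(OC(C)(C)C#C)cc2OCOC)c(OCOC)cc1OCOC | intermediate
10 | rac-5,7,2'-tris(methoxymethoxy)-4'-[(2-methylbut-3-yn-2-yl)oxy]-8-prenylflavanone | CC(C)=CCc1c(OCOC)cc(OCOC)c2c1OC(c1ccc(OC(C)(C)C#C)cc1OCOC)CC2=O | intermediate
11 | allenyl cyclohexadienone (C4'=O, sp3 C5' bearing the 3-methylbuta-1,2-dienyl group; not isolated) | CC(C)=CCc1c(OCOC)cc(OCOC)c2c1OC(C1=CC(C=C=C(C)C)C(=O)C=C1OCOC)CC2=O | intermediate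
12 | ortho-allenylphenol (4'-OH, 5'-(3-methylbuta-1,2-dienyl); not isolated) | CC(C)=CCc1c(OCOC)cc(OCOC)c2c1OC(c1cc(C=C=C(C)C)c(O)cc1OCOC)CC2=O | intermediate
13 | (Z)-vinyl ortho-quinone methide (C4'=O, C5'=CH–CH=C(CH3)2; not isolated) | CC(C)=CCc1c(OCOC)cc(OCOC)c2c1OC(C1=C/C(=C/C=C(C)C)C(=O)C=C1OCOC)CC2=O | intermediate
14 | rac-5,7-bis(methoxymethoxy)-2-[7-(methoxymethoxy)-2,2-dimethyl-2H-chromen-6-yl]-8-prenylchroman-4-one | CC(C)=CCc1c(OCOC)cc(OCOC)c2c1OC(c1cc3c(cc1OCOC)OC(C)(C)C=C3)CC2=O | intermediate
15 | (2S)-5,7-bis(methoxymethoxy)-2-[7-(methoxymethoxy)-2,2-dimethyl-2H-chromen-6-yl]-8-prenylchroman-4-one | CC(C)=CCc1c(OCOC)cc(OCOC)c2c1O[C@H](c1cc3c(cc1OCOC)OC(C)(C)C=C3)CC2=O | intermediate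
16 | (2S)-5,7-dihydroxy-2-(7-hydroxy-2,2-dimethyl-2H-chromen-6-yl)-8-(3-methylbut-2-en-1-yl)chroman-4-one | CC(C)=CCc1c(O)cc(O)c2c1O[C@H](c1cc3c(cc1O)OC(C)(C)C=C3)CC2=O | target

Total step count: 9. Longest linear sequence: 7 (steps 1, 2, 5, 6, 7, 8, 9).

Steps most likely to fail

**Step 7.** The [3,3] shift may go in part to C3', which would fuse ring D at the wrong edge of ring B. The tertiary propargyl ether may also fragment before it rearranges.
- The fallback sets out from 10 and comes back at 14. It separates C–C from C–O bond formation and closes the ring oxidatively, in the biomimetic manner.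
- Semihydrogenation of the alkyne (H2, Pd/CaCO3 poisoned with Pb(OAc)2, quinoline, EtOAc, rt) would give the rac-4'-O-(1,1-dimethylallyl) ether F1.
- Its aromatic Claisen rearrangement at lower temperature (toluene, about 110–130 °C) would deliver a normal prenyl group to C5'. This liberates O4'–H as the only phenol in rac-4'-hydroxy-5'-prenylflavanone F2, which can be freed chromatographically from any C3' isomer.
- DDQ (toluene, rt to 60 °C) would then abstract hydride from the C5' benzylic CH2 to give 13, which closes to 14.
- The 8-prenyl group is not expected to follow this path, because both of its ortho oxygens are alkylated.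

**Step 8.** Hydride transfer may be slow, and the rate difference between the enantiomers too small, because the peri 5-OMOM and the ortho 2'-OMOM groups crowd the ketone.
- The fallback sets out from 14 and comes back at 15. It moves the resolution to the alcohol oxidation level.
- NaBH4 (MeOH/THF, 0 °C) would give the rac-cis-flavan-4-ol F3.
- A lipase (Burkholderia cepacia lipase or Candida antarctica lipase B, vinyl acetate, MTBE, 30–40 °C) is expected to acylate the (4R)-configured aryl carbinol to the (2R,4R)-flavan-4-yl acetate F5. The (2S,4S)-flavan-4-ol F4 is left behind and separated.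
- Dess–Martin periodinane (NaHCO3, CH2Cl2, 0 °C) would return F4 to 15 without touching C2.

**Step 9.** Acid may ionise the doubly donor-activated benzylic C2–O1 bond, with loss of configurational purity. It may also add methanol or O7–H across the chromene and prenyl alkenes.
- The fallback sets out from 15 and comes back at 16. It replaces protic solvolysis by acetal-to-silyl-ether exchange under buffered, non-protic conditions.
- TMSOTf and 2,2'-bipyridyl (MeCN, 0 °C to rt) would convert the three aryl MOM ethers into the (2S)-tris(trimethylsilyl) ether F6.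
- Addition of water at neutral pH would hydrolyse F6 to 16.

Further compounds
F1 | step 7 | rac-5,7,2'-tris(methoxymethoxy)-4'-[(2-methylbut-3-en-2-yl)oxy]-8-prenylflavanone | CC(C)=CCc1c(OCOC)cc(OCOC)c2c1OC(c1ccc(OC(C)(C)C=C)cc1OCOC)CC2=O
F2 | step 7 | rac-4'-hydroxy-5,7,2'-tris(methoxymethoxy)-8,5'-diprenylflavanone | CC(C)=CCc1c(OCOC)cc(OCOC)c2c1OC(c1cc(CC=C(C)C)c(O)cc1OCOC)CC2=O
F3 | step 8 | rac-cis-flavan-4-ol from 14 (racemate, drawn without labels) | CC(C)=CCc1c(OCOC)cc(OCOC)c2c1OC(c1cc3c(cc1OCOC)OC(C)(C)C=C3)CC2O
F4 | step 8 | (2S,4S)-flavan-4-ol | CC(C)=CCc1c(OCOC)cc(OCOC)c2c1O[C@H](c1cc3c(cc1OCOC)OC(C)(C)C=C3)C[C@@H]2O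
F5 | step 8 | (2R,4R)-flavan-4-yl acetate | CC(C)=CCc1c(OCOC)cc(OCOC)c2c1O[C@@H](c1cc3c(cc1OCOC)OC(C)(C)C=C3)C[C@H]2OC(C)=O
F6 | step 9 | (2S)-5,7,2'-tris(trimethylsilyl) ether of 16 | CC(C)=CCc1c(O[Si](C)(C)C)cc(O[Si](C)(C)C)c2c1O[C@H](c1cc3c(cc1O[Si](C)(C)C)OC(C)(C)C=C3)CC2=O
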